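**Strategy.** The dihydrofuran ring is cut at O1–C2 and C3a–C3. This reveals a phenol acting as a 1,3-C,O-dinucleophile (ortho-lithiated phenoxide) and a two-carbon 1,2-dielectrophile in which C3 is an aldehyde carbon and C2 the α-carbon of an epoxide, (S)-2,3-epoxy-3-methylbutanal. In one flask the aryllithium adds to the aldehyde (Felkin–Anh) and the phenoxide then opens the epoxide 5-exo at C2 with inversion, giving the cis-2,3-disubstituted 2,3-dihydrobenzofuran-3-ol. The step exploits the vicinal C3 carbinol/C2 aryl ether pair of the furan ring; the epoxide oxygen ends on the exocyclic carbon, where it is later eliminated and the methyl group oxidised to the enal.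

Key step: step 4

Remark: atoms are numbered as in 1-benzofuran (O1, C2, C3, C3a, C7a). The target is the cis-(2R,3R) compound with an (R)-configured side-chain carbinol carbon.

Step 1
Reactants: 1 3-methylbut-2-en-1-ol (prenol)
Product: 2 [(2R)-3,3-dimethyloxiran-2-yl]methanol
Conditions: Ti(OiPr)4 (5 mol%), D-(−)-diethyl tartrate (6 mol%), t-BuOOH (isooctane), 4 Å MS, CH2Cl2, −20 °C; non-aqueous work-up, distillation
Reagents that add atoms: tert-butyl hydroperoxide, CC(C)(C)OO
Why: Katsuki–Sharpless asymmetric epoxidation of the primary allylic alcohol, in which the D-(−)-tartrate/titanium complex delivers the peroxide oxygen to the alkene face that gives the (R)-epoxy alcohol (mirror image of the L-(+)-tartrate outcome) and so sets the carbon that becomes C2.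

Step 2
Reactants: 2 [(2R)-3,3-dimethyloxiran-2-yl]methanol
Product: 3 (2S)-3,3-dimethyloxirane-2-carbaldehyde
Conditions: (COCl)2, DMSO, CH2Cl2, −78 °C; Et3N, −78 → 0 °C; short-path distillation, used at once
Reagents that add atoms: none
Why: Swern oxidation under non-acidic, low-temperature conditions converts the primary alcohol into the aldehyde without opening the epoxide or epimerising the oxirane CH (the change of descriptor from R to S is only a change of CIP priority), and the by-products are volatile or filterable so that the volatile aldehyde can be distilled.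

Step 3
Reactants: 4 1-(3-bromo-4-hydroxyphenyl)ethan-1-one
Product: 5 2-bromo-4-[(1R)-1-hydroxyethyl]phenol
Conditions: RuCl[(R,R)-TsDPEN](p-cymene) (1 mol%), HCO2H/Et3N (5:2), 30 °C
Reagents that add atoms: none
Why: Noyori asymmetric transfer hydrogenation of the aryl methyl ketone, in which the (R,R)-TsDPEN–Ru hydride transfers hydrogen through the six-membered outer-sphere transition state to the face that gives the (R)-1-arylethanol, while aryl bromide and phenol are tolerated under the formate conditions.

Step 4
Reactants: 5 2-bromo-4-[(1R)-1-hydroxyethyl]phenol; 3 (2S)-3,3-dimethyloxirane-2-carbaldehyde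
Product: 8 (2S,3R)-5-[(1R)-1-hydroxyethyl]-2-(2-hydroxypropan-2-yl)-2,3-dihydro-1-benzofuran-3-ol, via trilithiated arene 6 (not isolated), via anti-epoxy alcohol 7 (not isolated)
Conditions: 5 (1.15 equiv), n-BuLi (2.3 equiv), THF, −78 °C; t-BuLi (2.3 equiv), −78 °C; 3 (1.0 equiv), −78 °C; then MeOH, −78 → 40 °C
Reagents that add atoms: none
Why: Double O-deprotonation and bromine–lithium exchange give aryllithium 6, which adds 1,2 to aldehyde 3; after methanol is added only the phenol remains ionised, and the phenoxide attacks the epoxide at C2 in an SN2 opening. The closest known reaction types are the addition of organolithium reagents to α,β-epoxy aldehydes and the base-mediated cyclisation of ortho-(2,3-epoxy-3-methylbutyl)phenols to 2-(2-hydroxypropan-2-yl)-2,3-dihydrobenzofurans. The ring closes in the 5-exo-tet mode at the secondary epoxide carbon, which under basic conditions is preferred over 6-endo attack at the tertiary carbon. C3 is set by Felkin–Anh addition (epoxide C–O bond anti to the incoming aryl group, reinforced by the methyl group cis to the formyl group) to give the anti-epoxy alcohol 7, and C2, set in step 1, is inverted in the ring closure, so that anti addition plus inversion gives the cis-2,3 relationship of the target. The step needs facial selectivity at the aldehyde and must avoid epoxide migration (Payne rearrangement) through the benzylic alkoxide, which is secured by protonating the alkoxides with methanol before warming. The benzylic stereocentre of 5 is carried as its alkoxide and is not touched, and because two enantioenriched fragments are joined, products from the minor enantiomers are diastereomers that can be separated.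

Step 5
Reactants: 8 (2S,3R)-5-[(1R)-1-hydroxyethyl]-2-(2-hydroxypropan-2-yl)-2,3-dihydro-1-benzofuran-3-ol
Product: 9 (2S,3R)-2-(2-hydroxypropan-2-yl)-5-[(1R)-1-(3-methylbutanoyloxy)ethyl]-2,3-dihydro-1-benzofuran-3-yl 3-methylbutanoate
Conditions: (i-BuCO)2O (2.5 equiv), DMAP (0.2 equiv), Et3N, CH2Cl2, 0 → 23 °C
Reagents that add atoms: 3-methylbutanoic anhydride, CC(C)CC(=O)OC(=O)CC(C)C
Why: DMAP-catalysed O-acylation (retention at both carbinol carbons) esterifies the two secondary benzylic hydroxyl groups, while the hindered tertiary alcohol should not react at this temperature with a limited amount of anhydride.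

Step 6
Reactants: 9 (2S,3R)-2-(2-hydroxypropan-2-yl)-5-[(1R)-1-(3-methylbutanoyloxy)ethyl]-2,3-dihydro-1-benzofuran-3-yl 3-methylbutanoate
Product: 10 (2R,3R)-5-[(1R)-1-(3-methylbutanoyloxy)ethyl]-2-(prop-1-en-2-yl)-2,3-dihydro-1-benzofuran-3-yl 3-methylbutanoate
Conditions: Burgess reagent (2 equiv), toluene, 50 °C
Reagents that add atoms: none
Why: Burgess dehydration, in which the tertiary sulfamate undergoes thermal syn-elimination (Ei) under neutral conditions that spare the benzylic esters, and loss of one of the six methyl hydrogens is favoured statistically and sterically over loss of H-2, which would need a crowded rotamer and give an enol ether (the descriptor at C2 changes from S to R only by CIP priority).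

Step 7
Reactants: 10 (2R,3R)-5-[(1R)-1-(3-methylbutanoyloxy)ethyl]-2-(prop-1-en-2-yl)-2,3-dihydro-1-benzofuran-3-yl 3-methylbutanoate
Product: 12 (2R,3R)-5-[(1R)-1-(3-methylbutanoyloxy)ethyl]-2-(3-oxoprop-1-en-2-yl)-2,3-dihydro-1-benzofuran-3-yl 3-methylbutanoate (target), via allylic alcohol 11 (not isolated)
Conditions: SeO2 (1.5 equiv), 1,4-dioxane, 70 °C
Reagents that add atoms: selenium dioxide, O=[Se]=O
Why: Riley oxidation, in which the ene reaction of SeO2 at the terminal carbon of the 1,1-disubstituted alkene takes a methyl hydrogen (CH3 preferred over the ring CH), the [2,3]-sigmatropic shift gives allylic alcohol 11 and further oxidation by SeO2 gives the 2-substituted acrolein without touching a stereocentre.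

**Compound list**

1 | 3-methylbut-2-en-1-ol (prenol) | CC(C)=CCO | starting material
2 | [(2R)-3,3-dimethyloxiran-2-yl]methanol | CC1(C)[C@@H](CO)O1 | intermediate
3 | (2S)-3,3-dimethyloxirane-2-carbaldehyde | CC1(C)[C@@H](C=O)O1 | intermediate
4 | 1-(3-bromo-4-hydroxyphenyl)ethan-1-one | CC(=O)c1ccc(O)c(Br)c1 | starting material
5 | 2-bromo-4-[(1R)-1-hydroxyethyl]phenol | C[C@@H](O)c1ccc(O)c(Br)c1 | intermediate
6 | lithium 2-lithio-4-[(1R)-1-(lithiooxy)ethyl]phenoxide (trilithiated arene) | [Li]c1cc([C@@H](C)O[Li])ccc1O[Li] | intermediate (not isolated)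
7 | 2-{(R)-[(2R)-3,3-dimethyloxiran-2-yl](hydroxy)methyl}-4-[(1R)-1-hydroxyethyl]phenol (anti-epoxy alcohol, present as its lithium salts) | CC1(C)O[C@@H]1[C@H](O)c1cc([C@@H](C)O)ccc1O | intermediate (not isolated)
8 | (2S,3R)-5-[(1R)-1-hydroxyethyl]-2-(2-hydroxypropan-2-yl)-2,3-dihydro-1-benzofuran-3-ol | CC(C)(O)[C@H]1Oc2ccc([C@@H](C)O)cc2[C@H]1O | intermediate
9 | (2S,3R)-2-(2-hydroxypropan-2-yl)-5-[(1R)-1-(3-methylbutanoyloxy)ethyl]-2,3-dihydro-1-benzofuran-3-yl 3-methylbutanoate | CC(C)(O)[C@H]1Oc2ccc([C@@H](C)OC(=O)CC(C)C)cc2[C@H]1OC(=O)CC(C)C | intermediate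
10 | (2R,3R)-5-[(1R)-1-(3-methylbutanoyloxy)ethyl]-2-(prop-1-en-2-yl)-2,3-dihydro-1-benzofuran-3-yl 3-methylbutanoate | C=C(C)[C@H]1Oc2ccc([C@@H](C)OC(=O)CC(C)C)cc2[C@H]1OC(=O)CC(C)C | intermediate
11 | (2R,3R)-2-(3-hydroxyprop-1-en-2-yl)-5-[(1R)-1-(3-methylbutanoyloxy)ethyl]-2,3-dihydro-1-benzofuran-3-yl 3-methylbutanoate | C=C(CO)[C@H]1Oc2ccc([C@@H](C)OC(=O)CC(C)C)cc2[C@H]1OC(=O)CC(C)C | intermediate (not isolated)
12 | (2R,3R)-5-[(1R)-1-(3-methylbutanoyloxy)ethyl]-2-(3-oxoprop-1-en-2-yl)-2,3-dihydro-1-benzofuran-3-yl 3-methylbutanoate (CNP0316116.1) | C=C(C=O)[C@H]1Oc2ccc([C@@H](C)OC(=O)CC(C)C)cc2[C@H]1OC(=O)CC(C)C | target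

**Step count.** Total: 7 steps. Longest linear sequence: 6 steps (1, 2, 4, 5, 6, 7).

**Steps most likely to fail**

1. Step 4. The dilithium salt of 5 may be poorly soluble, so that bromine–lithium exchange is incomplete or the aryllithium is quenched by proton transfer. Facial selectivity in the carbonyl addition may be eroded, and the epoxide may migrate through the benzylic alkoxide before ring closure. Fallback: setting out from 5, both hydroxyl groups are silylated (TBSCl, imidazole, DMF) to give the bis(tert-butyldimethylsilyl) ether F1. Exchange with t-BuLi (THF, −78 °C) gives the soluble mono-aryllithium F2, which adds to 3 to give the silylated anti-epoxy alcohol F3. AcOH (1 equiv) and then Bu4NF are added to the same flask. Fluoride unmasks the phenoxide as the only anion, which closes the ring 5-exo at C2, and it also removes the second silyl group. The route is rejoined at 8.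

2. Step 6. A proton may be lost from C2 in place of a methyl group (giving the enol ether), or the sulfamate may ionise with participation of the cis ester, followed by loss of the C3 ester and aromatisation to the benzofuran. Fallback: setting out from 8, the elimination is moved ahead of the esterification. The two secondary alcohols are silylated (TESCl, imidazole, DMF, 0 °C) to give the bis(triethylsilyl) ether F4, which has no acyl leaving group at C3. The tertiary alcohol is eliminated by a pyridine-mediated anti-E2 of its chlorosulfite (SOCl2, pyridine, −20 °C) to give the isopropenyl bis(silyl) ether F5. HF·pyridine then frees the isopropenyl diol F6, which is esterified as in step 5. The route is rejoined at 10.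

3. Step 7. The oxidation may stall at the allylic alcohol, and hot selenous acid may cause loss of the C3 ester with aromatisation or over-oxidation. Fallback: setting out from 10, an ene-type chlorination with hypochlorous acid (NaOCl, CeCl3·7H2O, CH2Cl2/H2O, 0 °C) gives the 2-(chloromethyl)allyl compound F7. This is oxidised under Ganem/Kornblum-type conditions (4-methylmorpholine N-oxide, NaI cat., MeCN, 40 °C) to the enal. The route is rejoined at 12.

**Further compounds**

F1 | step 4 | tert-butyl{(1R)-1-[3-bromo-4-(tert-butyldimethylsilyloxy)phenyl]ethoxy}dimethylsilane | C[C@@H](O[Si](C)(C)C(C)(C)C)c1ccc(O[Si](C)(C)C(C)(C)C)c(Br)c1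
F2 | step 4 | {2-(tert-butyldimethylsilyloxy)-5-[(1R)-1-(tert-butyldimethylsilyloxy)ethyl]phenyl}lithium | C[C@@H](O[Si](C)(C)C(C)(C)C)c1ccc(O[Si](C)(C)C(C)(C)C)c([Li])c1
F3 | step 4 | (R)-{2-(tert-butyldimethylsilyloxy)-5-[(1R)-1-(tert-butyldimethylsilyloxy)ethyl]phenyl}[(2R)-3,3-dimethyloxiran-2-yl]methanol | CC1(C)O[C@@H]1[C@H](O)c1cc([C@@H](C)O[Si](C)(C)C(C)(C)C)ccc1O[Si](C)(C)C(C)(C)C
F4 | step 6 | 2-{(2S,3R)-3-(triethylsilyloxy)-5-[(1R)-1-(triethylsilyloxy)ethyl]-2,3-dihydro-1-benzofuran-2-yl}propan-2-ol | CC(C)(O)[C@H]1Oc2ccc([C@@H](C)O[Si](CC)(CC)CC)cc2[C@H]1O[Si](CC)(CC)CC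
F5 | step 6 | triethyl{(1R)-1-[(2R,3R)-2-(prop-1-en-2-yl)-3-(triethylsilyloxy)-2,3-dihydro-1-benzofuran-5-yl]ethoxy}silane | C=C(C)[C@H]1Oc2ccc([C@@H](C)O[Si](CC)(CC)CC)cc2[C@H]1O[Si](CC)(CC)CC
F6 | step 6 | (2R,3R)-5-[(1R)-1-hydroxyethyl]-2-(prop-1-en-2-yl)-2,3-dihydro-1-benzofuran-3-ol | C=C(C)[C@H]1Oc2ccc([C@@H](C)O)cc2[C@H]1O
F7 | step 7 | (2R,3R)-2-(3-chloroprop-1-en-2-yl)-5-[(1R)-1-(3-methylbutanoyloxy)ethyl]-2,3-dihydro-1-benzofuran-3-yl 3-methylbutanoate | C=C(CCl)[C@H]1Oc2ccc([C@@H](C)OC(=O)CC(C)C)cc2[C@H]1OC(=O)CC(C)C
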